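**Retrosynthetic overview** (cembrane numbering: C1 = CH carrying the acrylate, C3/C4 diol, C7=C8, C11 carbinol, C12–O lactone, C16 lactone C=O)
1. The C20 skeleton is two C10 keto aldehydes joined head to tail: C4–C11 from 1,5-dimethyl-1,5-cyclooctadiene (the ring fixes 7Z) and C12–C14/C1–C3/C15–C17 from (R)-limonene (supplies C1).
2. Last disconnection, C3–C4 (14-membered ring): the diol is opened to aldehyde C3 + methyl ketone C4, closed by titanium-mediated ketyl (pinacol) coupling.
3. Key disconnection, C11–C12: the C11 aldehyde is used as its 2-lithio-1,3-dithiane (acyl anion) and added to the C12 methyl ketone; the tertiary alkoxide closes the ε-lactone on the C16 ester in the same flask.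
4. C11–OH comes from CBS reduction after dithiane removal; the C16 oxidation level is put on limonene before ring cleavage.
5. Ring order: ε-lactone first (step 8), 14-membered carbocycle last (step 12).

Assumption: the SMILES is taken literally, i.e. (1R,3R,4S,7Z,11S,12R), and commercial 1,5-dimethyl-1,5-cyclooctadiene is freed from its 1,6-isomer before use.

**Step 1**
Reactants: 1 (1Z,5Z)-1,5-dimethylcycloocta-1,5-diene
Product: 3 (4Z)-4-methyl-8-oxonon-4-enal, via methoxy hydroperoxide 2 (not isolated)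
Conditions: O3 (0.9 equiv), CH2Cl2/MeOH 4:1, −78 °C; then Me2S, −78 °C → rt
Reagents that add atoms: ozone ([O-][O+]=O)
Why: Criegee ozonolysis with sub-stoichiometric ozone cleaves one of the two equivalent trisubstituted ring alkenes (carbonyl oxide trapped by methanol as 2, then reduced), and the Z geometry of the surviving alkene is inherited from the eight-membered ring.

**Step 2**
Reactants: 3 (4Z)-4-methyl-8-oxonon-4-enal
Product: 4 (5Z)-8-(1,3-dithian-2-yl)-6-methyloct-5-en-2-one
Conditions: HS(CH2)3SH (1.05 equiv), BF3·OEt2 (10 mol%), CH2Cl2, −40 °C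
Reagents that add atoms: propane-1,3-dithiol (SCCCS)
Why: Lewis-acid dithioacetalisation is far faster for the aldehyde than for the methyl ketone at low temperature, so only C11 is converted into the dithiane.

**Step 3**
Reactants: 4 (5Z)-8-(1,3-dithian-2-yl)-6-methyloct-5-en-2-one
Product: 5 2-[(3Z)-3-methyl-6-(2-methyl-1,3-dioxolan-2-yl)hex-3-en-1-yl]-1,3-dithiane
Conditions: HOCH2CH2OH, PPTS (cat.), benzene, reflux, Dean–Stark
Reagents that add atoms: ethane-1,2-diol (OCCO)
Why: Acid-catalysed ketalisation with azeotropic water removal masks the C4 ketone, leaving the dithiane C–H as the only site that n-BuLi will deprotonate.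

**Step 4**
Reactants: 6 (R)-(+)-limonene
Product: 9 2-[(1R)-4-methylcyclohex-3-en-1-yl]prop-2-en-1-ol, via allyllithium 7 (not isolated), via allylboronate 8 (not isolated)
Conditions: n-BuLi, TMEDA, hexane, 25 °C, 24 h; B(OMe)3, THF, −78 °C; then 30% H2O2, aq NaOH, 0 °C
Reagents that add atoms: hydrogen peroxide (OO)
Why: Allylic metalation of limonene by n-BuLi·TMEDA occurs at the isopropenyl methyl, and borylation followed by oxidation gives the primary allylic alcohol while the ring stereocentre (the future C1, R) is untouched.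

**Step 5**
Reactants: 9 2-[(1R)-4-methylcyclohex-3-en-1-yl]prop-2-en-1-ol
Product: 11 2-[(1R)-4-methylcyclohex-3-en-1-yl]prop-2-enoic acid, via enal 10 (not isolated)
Conditions: TEMPO (20 mol%), PhI(OAc)2 (2.4 equiv), MeCN/H2O 1:1, rt
Reagents that add atoms: water (O)
Why: TEMPO/PhI(OAc)2 oxidation (Epp–Widlanski) takes the primary allylic alcohol through enal 10 and its hydrate to the acrylic acid without touching the ring alkene or the stereocentre.

**Step 6**
Reactants: 11 2-[(1R)-4-methylcyclohex-3-en-1-yl]prop-2-enoic acid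
Product: 12 methyl 2-[(1R)-4-methylcyclohex-3-en-1-yl]prop-2-enoate
Conditions: MeI, K2CO3, DMF, rt
Reagents that add atoms: iodomethane (CI)
Why: SN2 O-methylation of the carboxylate gives the ester that later serves as the internal acyl donor.

**Step 7**
Reactants: 12 methyl 2-[(1R)-4-methylcyclohex-3-en-1-yl]prop-2-enoate
Product: 14 methyl (3R)-3-(2,2-dimethoxyethyl)-2-methylidene-6-oxoheptanoate, via hydroperoxy ketal 13 (not isolated)
Conditions: O3, CH2Cl2/MeOH 5:1, −78 °C (Sudan Red end point); TsOH·H2O (10 mol%), rt; NaHCO3, Me2S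
Reagents that add atoms: ozone ([O-][O+]=O); methanol (CO)
Why: Schreiber's unsymmetrical ozonolysis cleaves only the electron-rich ring alkene (the acrylate is inert), the carbonyl oxide forming on the methyl-bearing carbon and ending as the C12 ketone while the C3 aldehyde is acetalised in situ.

**Step 8**
Reactants: 5 2-[(3Z)-3-methyl-6-(2-methyl-1,3-dioxolan-2-yl)hex-3-en-1-yl]-1,3-dithiane; 14 methyl (3R)-3-(2,2-dimethoxyethyl)-2-methylidene-6-oxoheptanoate
Product: 17 (4R,7R)-4-(2,2-dimethoxyethyl)-7-methyl-3-methylidene-7-{2-[(3Z)-3-methyl-6-(2-methyl-1,3-dioxolan-2-yl)hex-3-en-1-yl]-1,3-dithian-2-yl}oxepan-2-one, via lithiated dithiane 15 (not isolated), via lithium alkoxide 16 (not isolated)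
Conditions: 5 (1.1 equiv), n-BuLi, THF, −30 °C, 2 h; 14, −78 °C, 1 h; −78 → −10 °C; AcOH
Reagents that add atoms: none
Why: Corey–Seebach reaction in which the 2-lithio-1,3-dithiane 15 (acyl-anion equivalent of the C11 aldehyde) adds 1,2 to the C12 methyl ketone, joining two carbonyl carbons, and alkoxide 16 closes the ε-lactone by 7-exo-trig transesterification; the addition has no useful facial bias at C12, the (12R) alkoxide should close faster (both large groups pseudo-equatorial on the twist-chair), and the (12R) lactone is separated from its C12 epimer here.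

**Step 9**
Reactants: 17 the dithiane lactone from step 8
Product: 18 (4R,7R)-4-(2,2-dimethoxyethyl)-7-methyl-3-methylidene-7-[(4Z)-4-methyl-7-(2-methyl-1,3-dioxolan-2-yl)hept-4-enoyl]oxepan-2-one
Conditions: PhI(OCOCF3)2 (1.5 equiv), NaHCO3, MeCN/H2O 9:1, 0 °C
Reagents that add atoms: water (O)
Why: Oxidative dithiane hydrolysis (Stork's hypervalent-iodine method) under buffered conditions unmasks the C11 ketone while sparing acetal, ketal, alkenes and lactone.

**Step 10**
Reactants: 18 the α-acyloxy ketone from step 9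
Product: 19 (4R,7R)-4-(2,2-dimethoxyethyl)-7-[(1S,4Z)-1-hydroxy-4-methyl-7-(2-methyl-1,3-dioxolan-2-yl)hept-4-en-1-yl]-7-methyl-3-methylideneoxepan-2-one
Conditions: (R)-Me-CBS (30 mol%), catecholborane (2 equiv), toluene, −78 °C
Reagents that add atoms: none
Why: Corey–Bakshi–Shibata reduction in which the (R)-oxazaborolidine treats the quaternary C12 as the large group and CH2-10 as the small one, giving the (11S) carbinol under reagent control, and catecholborane at −78 °C leaves the acrylate and the alkene alone.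

**Step 11**
Reactants: 19 the (11S) alcohol from step 10
Product: 20 (4R,7R)-7-[(1S,4Z)-1-hydroxy-4-methyl-8-oxonon-4-en-1-yl]-7-methyl-3-methylidene-4-(2-oxoethyl)oxepan-2-one
Conditions: PPTS, acetone/H2O 4:1, 45 °C
Reagents that add atoms: water (O)
Why: Mild acid hydrolysis of the dioxolane and the dimethyl acetal frees the C4 methyl ketone and the C3 aldehyde without affecting any stereocentre.

**Step 12**
Reactants: 20 the keto aldehyde from step 11
Product: 21 (1R,3R,4S,7Z,11S,12R)-3,4,11-trihydroxycembra-7,15(17)-dien-16,12-olide (target)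
Conditions: TiCl3(DME)1.5, Zn–Cu, DME, 25 °C, syringe-pump addition over 30 h (final 2 mM); aq K2CO3
Reagents that add atoms: none
Why: Titanium-induced intramolecular pinacol coupling (McMurry conditions, high dilution) in which the ketyl from the C3 aldehyde adds to the C4 ketone carbon on the titanium template, closing the 14-membered ring and creating C3 and C4 together; the cis (3R,4S) glycol is the hoped-for major isomer and is separated from the other diol isomers.

**Compound list**
1 | (1Z,5Z)-1,5-dimethylcycloocta-1,5-diene | C/C1=C/CC/C(C)=C\CC1 | starting material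
2 | (4Z)-8-hydroperoxy-8-methoxy-4-methylnon-4-enal (racemic at C8) | COC(C)(OO)CC/C=C(/C)CCC=O | intermediate
3 | (4Z)-4-methyl-8-oxonon-4-enal | CC(=O)CC/C=C(/C)CCC=O | intermediate
4 | (5Z)-8-(1,3-dithian-2-yl)-6-methyloct-5-en-2-one | CC(=O)CC/C=C(/C)CCC1SCCCS1 | intermediate
5 | 2-[(3Z)-3-methyl-6-(2-methyl-1,3-dioxolan-2-yl)hex-3-en-1-yl]-1,3-dithiane | CC1(CC/C=C(/C)CCC2SCCCS2)OCCO1 | intermediate
6 | (R)-(+)-limonene | CC1=CC[C@@H](CC1)C(C)=C | starting material
7 | {2-[(1R)-4-methylcyclohex-3-en-1-yl]prop-2-en-1-yl}lithium | CC1=CC[C@@H](CC1)C(=C)C[Li] | intermediate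
8 | dimethyl {2-[(1R)-4-methylcyclohex-3-en-1-yl]prop-2-en-1-yl}boronate | CC1=CC[C@@H](CC1)C(=C)CB(OC)OC | intermediate
9 | 2-[(1R)-4-methylcyclohex-3-en-1-yl]prop-2-en-1-ol | CC1=CC[C@@H](CC1)C(=C)CO | intermediate
10 | 2-[(1R)-4-methylcyclohex-3-en-1-yl]prop-2-enal | CC1=CC[C@@H](CC1)C(=C)C=O | intermediate
11 | 2-[(1R)-4-methylcyclohex-3-en-1-yl]prop-2-enoic acid | CC1=CC[C@@H](CC1)C(=C)C(O)=O | intermediate
12 | methyl 2-[(1R)-4-methylcyclohex-3-en-1-yl]prop-2-enoate | CC1=CC[C@@H](CC1)C(=C)C(=O)OC | intermediate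
13 | methyl (3R)-3-(2,2-dimethoxyethyl)-6-hydroperoxy-6-methoxy-2-methylideneheptanoate (C6 epimers) | COC(OC)C[C@@H](CCC(C)(OC)OO)C(=C)C(=O)OC | intermediate
14 | methyl (3R)-3-(2,2-dimethoxyethyl)-2-methylidene-6-oxoheptanoate | COC(OC)C[C@@H](CCC(C)=O)C(=C)C(=O)OC | intermediate
15 | 2-lithio-2-[(3Z)-3-methyl-6-(2-methyl-1,3-dioxolan-2-yl)hex-3-en-1-yl]-1,3-dithiane | CC1(CC/C=C(/C)CCC2([Li])SCCCS2)OCCO1 | intermediate
16 | lithium alkoxide of methyl (3R,6R)-3-(2,2-dimethoxyethyl)-6-hydroxy-2-methylidene-6-{2-[(3Z)-3-methyl-6-(2-methyl-1,3-dioxolan-2-yl)hex-3-en-1-yl]-1,3-dithian-2-yl}heptanoate (6R epimer shown) | [Li]O[C@](C)(CC[C@H](CC(OC)OC)C(=C)C(=O)OC)C1(CC/C(C)=C\CCC2(C)OCCO2)SCCCS1 | intermediate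
17 | (4R,7R)-4-(2,2-dimethoxyethyl)-7-methyl-3-methylidene-7-{2-[(3Z)-3-methyl-6-(2-methyl-1,3-dioxolan-2-yl)hex-3-en-1-yl]-1,3-dithian-2-yl}oxepan-2-one | C=C1C(=O)O[C@@](C)(C2(CC/C(C)=C\CCC3(C)OCCO3)SCCCS2)CC[C@@H]1CC(OC)OC | intermediate
18 | (4R,7R)-4-(2,2-dimethoxyethyl)-7-methyl-3-methylidene-7-[(4Z)-4-methyl-7-(2-methyl-1,3-dioxolan-2-yl)hept-4-enoyl]oxepan-2-one | C=C1C(=O)O[C@@](C)(C(=O)CC/C(C)=C\CCC2(C)OCCO2)CC[C@@H]1CC(OC)OC | intermediate
19 | (4R,7R)-4-(2,2-dimethoxyethyl)-7-[(1S,4Z)-1-hydroxy-4-methyl-7-(2-methyl-1,3-dioxolan-2-yl)hept-4-en-1-yl]-7-methyl-3-methylideneoxepan-2-one | C=C1C(=O)O[C@@](C)([C@@H](O)CC/C(C)=C\CCC2(C)OCCO2)CC[C@@H]1CC(OC)OC | intermediate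
20 | (4R,7R)-7-[(1S,4Z)-1-hydroxy-4-methyl-8-oxonon-4-en-1-yl]-7-methyl-3-methylidene-4-(2-oxoethyl)oxepan-2-one | C=C1C(=O)O[C@@](C)([C@@H](O)CC/C(C)=C\CCC(C)=O)CC[C@@H]1CC=O | intermediate
21 | (1R,3R,4S,7Z,11S,12R)-3,4,11-trihydroxycembra-7,15(17)-dien-16,12-olide | C=C1C(=O)O[C@]2(C)CC[C@@H]1C[C@@H](O)[C@@](C)(O)CC/C=C(/C)CC[C@@H]2O | target

**Totals**
Total step count: 12 (steps 1–3 and 4–7 in the two branches, steps 8–12 after convergence).
Longest linear sequence: 9 steps (6 → 9 → 11 → 12 → 14 → 17 → 18 → 19 → 20 → 21).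

**Three steps most likely to fail**

Step 8 (dithiane addition and lactonisation). The addition to the C12 ketone has no intrinsic facial control, so at best about half of the material is the (12R) lactone. Conjugate addition to the acrylate or a sluggish seven-ring closure would cut this further. The fallback sets out from 14 (with 3 as partner) and returns at 20, replacing steps 2, 3 and 8–11. It reverses the polarity at the ketone carbon instead of the aldehyde carbon. Kinetic enolisation and triflation of 14 (KHMDS, PhNTf2, THF, −78 °C) gives enol triflate F1. Catalytic asymmetric Ni/Cr (Nozaki–Hiyama–Kishi) coupling of F1 with keto aldehyde 3 (CrCl2, cat. NiCl2, chiral sulfonamide ligand) gives allylic alcohol F2, with (11S) set by the ligand. TESCl/imidazole gives silyl ether F3, which blocks 5-exo iodoetherification onto C7=C8. LiOH gives carboxylic acid F4. Iodolactonisation (I2, NaHCO3, MeCN, 0 °C) gives iodolactone F5, the carboxylate adding to C12 anti to iodine on the face set by the allylic C11–O stereocentre (inside-alkoxy model). Bu3SnH/Et3B gives lactone F6, and aqueous AcOH removes the TES group and the acetal to deliver 20.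

Step 12 (macrocyclic pinacol coupling). Low-valent titanium may reduce the α-methylene lactone, and the cis (3R,4S) diol is only one of four possible isomers; the template argument is not firm. The fallback sets out from 19 and returns at 21; it protects the Michael acceptor before the reductive closure but does not by itself improve the diol ratio. Dimethylamine in THF adds to 19 to give amine adduct F7 (C15 epimers, inconsequential). PPTS in aqueous acetone gives amino keto aldehyde F8. The titanium closure is run on F8 to give macrocyclic amino triol F9. MeI followed by NaHCO3 (quaternisation, β-elimination) regenerates the methylene lactone and gives 21.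

Step 10 (CBS reduction). The ketone is hindered and α-acyloxy, next to a quaternary centre; slow reduction, lactone acyl shift to O11 or poor induction would erode (11S). The fallback sets out from 17 and returns at 21; it moves the reduction to the rigid macrocycle. PPTS in aqueous acetone on 17 frees ketone and aldehyde with the dithiane still in place, giving keto aldehyde F10. The titanium pinacol closure then gives dithiane diol F11. PhI(OCOCF3)2/NaHCO3 unmasks macrocyclic ketone F12. Reduction of F12 with Zn(BH4)2 (chelation to the lactone oxygen), or again (R)-CBS/catecholborane, gives 21.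

**Further compounds**
F1 | step 8 | methyl (3R)-3-(2,2-dimethoxyethyl)-2-methylidene-6-[(trifluoromethanesulfonyl)oxy]hept-6-enoate | COC(OC)C[C@@H](CCC(=C)OS(=O)(=O)C(F)(F)F)C(=C)C(=O)OC
F2 | step 8 | methyl (3R,7S,10Z)-3-(2,2-dimethoxyethyl)-7-hydroxy-10-methyl-2,6-dimethylidene-14-oxopentadec-10-enoate | COC(OC)C[C@@H](CCC(=C)[C@@H](O)CC/C(C)=C\CCC(C)=O)C(=C)C(=O)OC
F3 | step 8 | methyl (3R,7S,10Z)-3-(2,2-dimethoxyethyl)-10-methyl-2,6-dimethylidene-14-oxo-7-[(triethylsilyl)oxy]pentadec-10-enoate | COC(OC)C[C@@H](CCC(=C)[C@@H](O[Si](CC)(CC)CC)CC/C(C)=C\CCC(C)=O)C(=C)C(=O)OC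
F4 | step 8 | (3R,7S,10Z)-3-(2,2-dimethoxyethyl)-10-methyl-2,6-dimethylidene-14-oxo-7-[(triethylsilyl)oxy]pentadec-10-enoic acid | COC(OC)C[C@@H](CCC(=C)[C@@H](O[Si](CC)(CC)CC)CC/C(C)=C\CCC(C)=O)C(=C)C(O)=O
F5 | step 8 | (4R,7R)-4-(2,2-dimethoxyethyl)-7-(iodomethyl)-3-methylidene-7-{(1S,4Z)-4-methyl-8-oxo-1-[(triethylsilyl)oxy]non-4-en-1-yl}oxepan-2-one | C=C1C(=O)O[C@@](CI)([C@@H](O[Si](CC)(CC)CC)CC/C(C)=C\CCC(C)=O)CC[C@@H]1CC(OC)OC
F6 | step 8 | (4R,7R)-4-(2,2-dimethoxyethyl)-7-methyl-3-methylidene-7-{(1S,4Z)-4-methyl-8-oxo-1-[(triethylsilyl)oxy]non-4-en-1-yl}oxepan-2-one | C=C1C(=O)O[C@@](C)([C@@H](O[Si](CC)(CC)CC)CC/C(C)=C\CCC(C)=O)CC[C@@H]1CC(OC)OC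
F7 | step 12 | (4R,7R)-4-(2,2-dimethoxyethyl)-3-[(dimethylamino)methyl]-7-[(1S,4Z)-1-hydroxy-4-methyl-7-(2-methyl-1,3-dioxolan-2-yl)hept-4-en-1-yl]-7-methyloxepan-2-one (C3 epimers) | CN(C)CC1C(=O)O[C@@](C)([C@@H](O)CC/C(C)=C\CCC2(C)OCCO2)CC[C@@H]1CC(OC)OC
F8 | step 12 | (4R,7R)-3-[(dimethylamino)methyl]-7-[(1S,4Z)-1-hydroxy-4-methyl-8-oxonon-4-en-1-yl]-7-methyl-4-(2-oxoethyl)oxepan-2-one (C3 epimers) | CN(C)CC1C(=O)O[C@@](C)([C@@H](O)CC/C(C)=C\CCC(C)=O)CC[C@@H]1CC=O
F9 | step 12 | (1R,3R,4S,7Z,11S,12R)-17-(dimethylamino)-3,4,11-trihydroxycembr-7-en-16,12-olide (C15 epimers) | CN(C)CC1C(=O)O[C@]2(C)CC[C@@H]1C[C@@H](O)[C@@](C)(O)CC/C=C(/C)CC[C@@H]2O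
F10 | step 10 | (4R,7R)-7-methyl-3-methylidene-7-{2-[(3Z)-3-methyl-7-oxooct-3-en-1-yl]-1,3-dithian-2-yl}-4-(2-oxoethyl)oxepan-2-one | C=C1C(=O)O[C@@](C)(C2(CC/C(C)=C\CCC(C)=O)SCCCS2)CC[C@@H]1CC=O
F11 | step 10 | (1R,3R,4S,7Z,12R)-3,4-dihydroxy-11,11-(propane-1,3-diyldisulfanediyl)cembra-7,15(17)-dien-16,12-olide | C=C1C(=O)O[C@]2(C)CC[C@@H]1C[C@@H](O)[C@@](C)(O)CC/C=C(/C)CCC23SCCCS3
F12 | step 10 | (1R,3R,4S,7Z,12R)-3,4-dihydroxy-11-oxocembra-7,15(17)-dien-16,12-olide | C=C1C(=O)O[C@]2(C)CC[C@@H]1C[C@@H](O)[C@@](C)(O)CC/C=C(/C)CCC2=O
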